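## Retrosynthetic overview
1. The last bond made is C4–C2(stilbene). Unprotected piceatannol captures a 2,3-cis flavan-4-yl cation on the face anti to the 3-OH, as in tannin biosynthesis, and this sets C4.
2. The cation comes from an all-cis flavan-3,4-diol. Its C2 and C3 centres are set together by one enantioselective syn-hydrogenation of a flat flavonol. This parallels the plant's detour through a planar ring C to reach 2,3-cis units.
3. Ring C is the only ring built. It forms by oxidative 6-endo oxa-Michael closure of unprotected isoliquiritigenin (chalcone → flavanone enolate → dihydroflavonol → flavonol in one flask).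
4. The chalcone comes from 2,4-dihydroxyacetophenone and 4-hydroxybenzaldehyde. Rings A and B and both stilbene rings (D, E) are bought.
5. Order: chalcone → ring C → C2/C3 → C4–aryl bond. The stilbene alkene enters only after the hydrogenation.

Assumption: piceatannol is bought as a bulk natural stilbene. The (R,R)-ligand written in step 4 is taken to be the antipode that gives 2R,3R. If the first run shows the opposite sense, the equally available (S,S)-ligand is used.

The target is (2R,3R,4R): 2,3-cis and 3,4-trans, i.e. epiguibourtinidol-(4β→2)-piceatannol.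

## Route

Step 1
Reactants: 1 2,4-dihydroxyacetophenone; 2 4-hydroxybenzaldehyde
Product: 3 isoliquiritigenin [(E)-1-(2,4-dihydroxyphenyl)-3-(4-hydroxyphenyl)prop-2-en-1-one]
Conditions: KOH (60% aq), EtOH, rt, 72 h; then aq HCl
Reagents that add atoms: none
Why: Claisen–Schmidt (crossed aldol) condensation in which only the ketone can enolise, and E1cB dehydration gives the conjugated, thermodynamically preferred E-enone without any phenol protection.

Step 2
Reactants: 3 isoliquiritigenin
Product: 5 resokaempferol (3,7,4'-trihydroxyflavone), via racemic trans-garbanzol 4 (not isolated)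
Conditions: 30% aq H2O2, NaOH (5 M aq), MeOH, 0 °C → rt, 16 h; then aq HCl
Reagents that add atoms: hydrogen peroxide, OO
Why: Algar–Flynn–Oyamada reaction, in which the 2'-phenoxide closes ring C by 6-endo oxa-Michael addition (the chalcone isomerase step), the enolate is hydroxylated at C3 by H2O2 to give 4, and 4 is oxidised on to the flavonol; the missing 6'-substituent disfavours aurone formation, and the transient stereocentres are erased on purpose.

Step 3
Reactants: 5 resokaempferol
Product: 6 3,7,4'-triacetoxyflavone
Conditions: Ac2O, pyridine, rt, 6 h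
Reagents that add atoms: acetic anhydride, CC(=O)OC(C)=O
Why: Exhaustive O-acylation removes the acidic, metal-chelating 3-hydroxy-4-keto and phenol functions, makes the pyranone more electron-poor for hydride addition, and gives a crystalline, toluene-soluble substrate.

Step 4
Reactants: 6 3,7,4'-triacetoxyflavone
Product: 8 (2R,3R,4R)-3,7,4'-triacetoxyflavan-4-ol (2,3-cis-3,4-cis), via cis-triacetoxyflavanone 7 (not isolated)
Conditions: [Ru(cod)(2-methylallyl)2] (5 mol %), 1,3-bis[(1R)-1-(naphthalen-1-yl)ethyl]-4,5-dihydroimidazolium tetrafluoroborate (10 mol %), KOtBu (10 mol %), n-hexane, 70 °C, 16 h, filtered; then 6, toluene, H2 (120 bar), 30 °C, 48 h; recrystallise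
Reagents that add atoms: none
Why: Proposed new method: the chiral bis(NHC)–ruthenium hydride known to hydrogenate flavones enantioselectively to 2,4-cis-flavan-4-ols is extended here to a 3-acyloxyflavone; both hydrogens reach C2 and C3 from the catalyst-selected face of the flat pyranone (syn addition), so the 2-aryl and 3-OAc groups end up cis (2R,3R in flavan numbering); the electron-withdrawing and possibly Ru-coordinating enol acetate offsets the extra substitution, the base-free filtered catalyst avoids C3 epimerisation of ketone 7, and 7 is then reduced anti to its axial 3-OAc to an alcohol whose C4 configuration is lost in step 5 and does not matter; the closest known reaction types are the asymmetric hydrogenation of flavones and chromones and the classical racemic Raney Ni hydrogenation of flavonols to 2,3-cis-3,4-cis-flavan-3,4-diols.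

Step 5
Reactants: 8 (2R,3R,4R)-3,7,4'-triacetoxyflavan-4-ol; 9 piceatannol [(E)-3,5,3',4'-tetrahydroxystilbene]
Product: 12 CNP0170061.2 [(2R,3R,4R)-epiguibourtinidol-(4β→2)-piceatannol], via free flavan-3,4-diol 10 (not isolated), via flavan-4-yl cation 11 (not isolated)
Conditions: K2CO3 (3.5 equiv), degassed MeOH, 0 °C, 1 h; then 9 (4 equiv), aq HCl to 0.1 M, rt, 16 h, Ar, dark; Sephadex LH-20 (excess 9 recovered)
Reagents that add atoms: none
Why: Base-catalysed transesterification frees 10, and dilute acid with the help of the 7-OH ionises the benzylic 4-OH to cation 11 (SN1, biomimetic proanthocyanidin-type Friedel–Crafts alkylation); the resorcinol ring of 9 attacks through C-2, which is ortho and para to its two OH groups and is the site established for acid condensations of flavan-3,4-diols with hydroxystilbenes; attack comes from the β face anti to the axial 3-OH, giving only the 3,4-trans (4R) product, while excess 9 suppresses self-condensation.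

## Compound list
1 | 2,4-dihydroxyacetophenone | CC(=O)c1ccc(O)cc1O | starting material
2 | 4-hydroxybenzaldehyde | O=Cc1ccc(O)cc1 | starting material
3 | isoliquiritigenin, (E)-2',4',4-trihydroxychalcone | O=C(/C=C/c1ccc(O)cc1)c1ccc(O)cc1O | intermediate
4 | racemic trans-garbanzol, (2R,3R)/(2S,3S)-3,7,4'-trihydroxyflavanone (not isolated) | Oc1ccc(cc1)[C@@H]1[C@@H](O)C(=O)c2ccc(O)cc2O1.Oc1ccc(cc1)[C@H]1[C@H](O)C(=O)c2ccc(O)cc2O1 | intermediate
5 | resokaempferol, 3,7,4'-trihydroxyflavone | O=c1c(O)c(-c2ccc(O)cc2)oc2cc(O)ccc12 | intermediate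
6 | 3,7,4'-triacetoxyflavone | CC(=O)Oc1ccc(cc1)-c1oc2cc(OC(C)=O)ccc2c(=O)c1OC(C)=O | intermediate
7 | (2R,3S)-2,3-cis-3,7,4'-triacetoxyflavanone (not isolated) | CC(=O)Oc1ccc([C@H]2Oc3cc(OC(C)=O)ccc3C(=O)[C@H]2OC(C)=O)cc1 | intermediate
8 | (2R,3R,4R)-2,3-cis-3,4-cis-3,7,4'-triacetoxyflavan-4-ol | CC(=O)Oc1ccc([C@H]2Oc3cc(OC(C)=O)ccc3[C@@H](O)[C@H]2OC(C)=O)cc1 | intermediate
9 | piceatannol, (E)-3,5,3',4'-tetrahydroxystilbene | Oc1cc(O)cc(/C=C/c2ccc(O)c(O)c2)c1 | starting material
10 | (2R,3R,4R)-2,3-cis-3,4-cis-flavan-3,4,7,4'-tetraol (not isolated) | Oc1ccc([C@H]2Oc3cc(O)ccc3[C@@H](O)[C@H]2O)cc1 | intermediate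
11 | (2R,3R)-3,7,4'-trihydroxyflavan-4-yl cation, the protonated ring A quinone methide (not isolated) | Oc1ccc([C@H]2Oc3cc(O)ccc3[CH+][C@H]2O)cc1 | intermediate
12 | CNP0170061.2, (2R,3R,4R)-4-{2-[(E)-2-(3,4-dihydroxyphenyl)ethenyl]-4,6-dihydroxyphenyl}-2-(4-hydroxyphenyl)chromane-3,7-diol | Oc1ccc([C@H]2Oc3cc(O)ccc3[C@H](c3c(O)cc(O)cc3/C=C/c3ccc(O)c(O)c3)[C@H]2O)cc1 | target

## Step count and risks
Total steps: 5. Longest linear sequence: 5 (1 → 3 → 5 → 6 → 8 → 12).

The three steps most likely to fail are step 4 (highest risk), step 2 and step 5.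

**Step 2.** The trianionic chalcone is a poor Michael acceptor, and H2O2 may degrade the electron-rich rings, so only a modest yield is expected.
- The fallback sets out from 3 and comes back at 6. It closes ring C without the C3 oxygen and adds that oxygen later.
- I2 (10 mol %) in DMSO at 130 °C converts 3 into 7,4'-dihydroxyflavone F1, and Ac2O/pyridine gives 7,4'-diacetoxyflavone F2.
- Dimethyldioxirane (acetone/CH2Cl2, 0 °C) epoxidises the C2=C3 bond to racemic 7,4'-diacetoxy-2,3-epoxyflavanone F3.
- F3 opens on silica gel or with a trace of TsOH to 7,4'-diacetoxy-3-hydroxyflavone F4, and Ac2O/pyridine then gives 6.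

**Step 4.** The tetrasubstituted enol acetate may be too hindered, the ee may be low, or ketone 7 may epimerise at C3 before it is reduced.
- The fallback sets out from 6 and comes back at 8. It replaces asymmetric catalysis by racemic syn-hydrogenation and resolution.
- H2 (100 bar) over Raney Ni in EtOAc at 60–80 °C gives racemic all-cis 3,7,4'-triacetoxyflavan-4-ol F5.
- F5 is resolved by preparative supercritical-fluid chromatography on an amylose tris(3,5-dimethylphenylcarbamate) phase.
- One enantiomer is 8. The (2S,3S,4S)-3,7,4'-triacetoxyflavan-4-ol F6 is discarded.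

**Step 5.** The quasi-equatorial 4-OH of the 3,4-cis diol may ionise slowly, 10 may self-condense, and the stilbene may suffer under longer acid exposure.
- The fallback sets out from 10 and comes back at 12. It replaces Brønsted-acid ionisation by thiophilic activation of an isolable C4 thioether under neutral conditions.
- Compound 10 is generated as in the first stage of step 5 and neutralised with AcOH. It is then heated with phenylmethanethiol in AcOH/EtOH to give (2R,3S,4S)-4-(benzylsulfanyl)flavan-3,7,4'-triol F7 (2,3-cis-3,4-trans), which is purified.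
- AgBF4 (2.5 equiv) in THF at 0 °C, in the presence of 9 (4 equiv), releases cation 11. Compound 9 captures it on the β face to give 12.

## Further compounds
F1 | step 2 | 7,4'-dihydroxyflavone | O=c1cc(-c2ccc(O)cc2)oc2cc(O)ccc12
F2 | step 2 | 7,4'-diacetoxyflavone | CC(=O)Oc1ccc(cc1)-c1cc(=O)c2ccc(OC(C)=O)cc2o1
F3 | step 2 | racemic 7,4'-diacetoxy-2,3-epoxyflavanone | CC(=O)Oc1ccc(cc1)[C@]12O[C@H]1C(=O)c1ccc(OC(C)=O)cc1O2.CC(=O)Oc1ccc(cc1)[C@@]12O[C@@H]1C(=O)c1ccc(OC(C)=O)cc1O2
F4 | step 2 | 7,4'-diacetoxy-3-hydroxyflavone | CC(=O)Oc1ccc(cc1)-c1oc2cc(OC(C)=O)ccc2c(=O)c1O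
F5 | step 4 | racemic 2,3-cis-3,4-cis-3,7,4'-triacetoxyflavan-4-ol | CC(=O)Oc1ccc([C@H]2Oc3cc(OC(C)=O)ccc3[C@@H](O)[C@H]2OC(C)=O)cc1.CC(=O)Oc1ccc([C@@H]2Oc3cc(OC(C)=O)ccc3[C@H](O)[C@@H]2OC(C)=O)cc1
F6 | step 4 | (2S,3S,4S)-3,7,4'-triacetoxyflavan-4-ol | CC(=O)Oc1ccc([C@@H]2Oc3cc(OC(C)=O)ccc3[C@H](O)[C@@H]2OC(C)=O)cc1
F7 | step 5 | (2R,3S,4S)-4-(benzylsulfanyl)flavan-3,7,4'-triol | Oc1ccc([C@H]2Oc3cc(O)ccc3[C@H](SCc3ccccc3)[C@H]2O)cc1
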